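The readings stem from a simulated flask on assumed constants; scatter was added.

1. Cedar was the charge I had to defend for the next run: does 3.0 M of E give enough more Q than larch's 2.0 M to be worth keeping?

| flask | E | remark | time |
|---|---|---|---|
| north-east | 0.69 M | run made earlier |  |
| oak | 0.60 M |  | 2.0 min |
| larch | 2.0 M |  | 2.0 min |
| elm | 1.0 M |  | 2.0 min |
| cedar | 3.0 M |  | 2.0 min |

north-east run (percent of the E charged)

| time / s | Q / % | E / % |
|---|---|---|
| 10.0 | 23.9 | 49.7 |
| 20.0 | 28.3 | 35.1 |
| 40.0 | 35.2 | 28.2 |
| 60.0 | 36.7 | 24.6 |
| 80.0 | 40.7 | 25.2 |

(each reading ± 1 percentage point)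

1. the flasks by amount of Q, in percent of the E charged, highest first, at 2.0 min (oak / larch / elm / cedar)
2. the amount of Q, in percent of the E charged of the flask you put first, at 2.0 min
3. the amount of Q, in percent of the E charged of the flask you put last, at 2.0 min

- in percentages every species weighs as the E in it: one Q counts as two
- the numbers in the tables scatter with a standard deviation of 1 percentage point

2. I wrote q and e for the fractions of the charge standing as Q and E. I took the balance quotient, q/(e² × charge), as my measure of how far a flask had gone; since q counts each Q as two E, this is twice the reaction quotient of two E to Q.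

3. In the north-east run this quotient climbed from 6.41 L mol⁻¹ at 40.0 s to 8.79 L mol⁻¹ at 60.0 s and 9.29 L mol⁻¹ at 80.0 s. Because the last reading stood highest, I carried that one, the balance quotient B, as a floor.

4. The readings leave an unseen share, which I took as proportional to e. So the charge obeys B × charge × e² + s × e = 1, where s × e covers E and the unseen share, with s = 2.35 at 80.0 s.

5. In logarithms, cedar's charge stands 0.638 of a power of ten above the north-east run, and q/e² rises by the same step, to 27.9.

6. Solving gave me 15.2% for e and 64.3% for q in cedar. The same reckoning gave 17.7% for e and 58.3% for q in larch, and 26.2% for e and 38.3% for q in oak.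

7. Cedar's lead over larch, 6 points, stands above the scatter, so I kept cedar.

8. The forecast gave cedar > larch > elm > oak, with top 62% and low 38%, and held that “2 min is near equilibrium for all flasks”. Its order matched mine, but its top stood below my cedar figure.

    2 E ⇌ Q (K = 6.80 L mol⁻¹, k = 0.0330 L mol⁻¹ s⁻¹)
    E ⇌ G (K = 1.40, k = 0.0450 s⁻¹)

The flasks ranked cedar > larch > elm > oak, the forecast's order, with cedar at 67.7% of its charge as Q and oak at 39.2%. Left until 20.0 min, cedar stood at 68.8%. At 2.00 min, with cedar's E at 13.3%, its quotient was 12.8 L mol⁻¹, above the carried 9.29 L mol⁻¹. For cedar's neighbour with 1.2 M of E, B and s give e = 21.2% and q = 50.1%, and at 2.00 min that flask held 52.6% as Q.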